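**Retrosynthetic overview**
1. Target ⇒ terminal alkyne 12 + iodophenol 14 (Sonogashira coupling / 5-endo-dig annulation; the benzofuran ring is formed last).
2. 12 ⇒ homoallylic alcohol 9 + (triisopropylsilyl)acetylene 10 (C4–C(sp) bond and the C4 methine centre by a new OH-directed Ir-catalysed Markovnikov hydroalkynylation).
3. 9 ⇒ encecalin 6 + allyl-B(pin) 7 (C2–C3 bond and the C2 carbinol centre by catalytic enantioselective allylboration).
4. 6 ⇒ precocene I 1 (formylation, MeMgBr, oxidation); 14 ⇒ 2',4'-dihydroxyacetophenone 13 (iodination).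
5. Ring order: the 2H-chromene is bought intact and carried through; the benzofuran is closed in the final step.

Assumption: side-chain locants C2 (carbinol) and C4 (methine) follow the hexynol numbering of 11/12; where the sense of induction of a chiral catalyst or ligand is not known for this substrate, the enantiomer that gives the stated product is used.

**Step 1**
Reactants: 1 precocene I (7-methoxy-2,2-dimethyl-2H-chromene)
Product: 3 7-methoxy-2,2-dimethyl-2H-chromene-6-carbaldehyde, via aryl iminium chloride 2 (not isolated)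
Conditions: (chloromethylene)dimethyliminium chloride (1.3 equiv), DMF, 0 °C → rt; then aq. NaHCO3
Reagents that add atoms: (chloromethylene)dimethyliminium chloride, C[N+](C)=CCl.[Cl-]; water, O
Why: Vilsmeier–Haack formylation: the chloroiminium electrophile attacks the most activated, least hindered arene position C6 (para to the ring O, ortho to OMe; C8 lies between two oxygens) and iminium 2 is hydrolysed on work-up; no stereocentre is formed.

**Step 2**
Reactants: 3 7-methoxy-2,2-dimethyl-2H-chromene-6-carbaldehyde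
Product: 5 rac-1-(7-methoxy-2,2-dimethyl-2H-chromen-6-yl)ethan-1-ol, via bromomagnesium alkoxide 4 (not isolated)
Conditions: MeMgBr (1.2 equiv), THF, 0 °C; then sat. aq. NH4Cl
Reagents that add atoms: methylmagnesium bromide, C[Mg]Br
Why: Grignard 1,2-addition to the aryl aldehyde; the carbinol centre is deliberately racemic because it is erased in step 3.

**Step 3**
Reactants: 5 rac-1-(7-methoxy-2,2-dimethyl-2H-chromen-6-yl)ethan-1-ol
Product: 6 encecalin [1-(7-methoxy-2,2-dimethyl-2H-chromen-6-yl)ethan-1-one]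
Conditions: MnO2 (10 equiv), CH2Cl2, rt
Reagents that add atoms: none
Why: MnO2 oxidation of an activated benzylic secondary alcohol to the aryl methyl ketone, which leaves the chromene C3=C4 bond untouched.

**Step 4**
Reactants: 6 encecalin; 7 allylboronic acid pinacol ester
Product: 9 (S)-2-(7-methoxy-2,2-dimethyl-2H-chromen-6-yl)pent-4-en-2-ol, via O-B(pin) borate 8 (not isolated)
Conditions: 7 (1.5 equiv), valine-derived chiral aminophenol catalyst (2.5 mol%), NaOt-Bu (5 mol%), MeOH (2 equiv), toluene, 22 °C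
Reagents that add atoms: none
Why: Catalytic enantioselective allylboration of a methyl ketone through a closed six-membered (Zimmerman–Traxler-type) transition state on the chiral aminophenol–boron catalyst; the catalyst enantiomer that delivers allyl to the Si face of the C=O (aryl versus methyl) gives the (S)-carbinol, and MeOH frees 9 from borate 8.

**Step 5**
Reactants: 9 (S)-2-(7-methoxy-2,2-dimethyl-2H-chromen-6-yl)pent-4-en-2-ol; 10 (triisopropylsilyl)acetylene
Product: 11 (2S,4S)-2-(7-methoxy-2,2-dimethyl-2H-chromen-6-yl)-4-methyl-6-(triisopropylsilyl)hex-5-yn-2-ol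
Conditions: [Ir(cod)Cl]2 (2.5 mol%), DTBM-SEGPHOS (6 mol%; enantiomer giving 4S, fixed by a two-run screen), 10 (2 equiv), THF, 60 °C, no base
Reagents that add atoms: none
Why: Proposed new method: tertiary-hydroxyl-directed, Ir(I)/bisphosphine-catalysed Markovnikov hydroalkynylation of an unactivated terminal alkene, in which oxidative addition of the silylacetylene C–H gives an Ir(III)(H)(alkynyl) species, the neutral OH binds Ir and delivers the alkene so that Ir–H insertion closes the five-membered O–Ir–C4 chelate (Ir at C4, H to C5) in preference to the six-membered linear one, and C(sp3)–C(sp) reductive elimination forms the C4–alkynyl bond with retention; the (4S) centre is set in the insertion by the chiral ligand (catalyst control over a weak 1,3-substrate bias), the undirected and hindered chromene alkene is not engaged, and omitting base avoids an Ir alkoxide that could undergo retro-allylation; the closest known reaction type is the Ir-catalysed, amide-carbonyl-directed enantioselective hydroalkynylation of unactivated alkenes with silylacetylenes, together with hydroxyl-directed Ir hydrogenation.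

**Step 6**
Reactants: 11 (2S,4S)-2-(7-methoxy-2,2-dimethyl-2H-chromen-6-yl)-4-methyl-6-(triisopropylsilyl)hex-5-yn-2-ol
Product: 12 (2S,4S)-2-(7-methoxy-2,2-dimethyl-2H-chromen-6-yl)-4-methylhex-5-yn-2-ol
Conditions: TBAF (1.2 equiv), THF, 0 °C → rt
Reagents that add atoms: none
Why: Fluoride-induced protodesilylation of the alkynyl–Si bond; neither stereocentre is affected.

**Step 7**
Reactants: 13 2',4'-dihydroxyacetophenone
Product: 14 1-(2,4-dihydroxy-5-iodophenyl)ethan-1-one
Conditions: ICl (1.0 equiv), AcOH, rt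
Reagents that add atoms: iodine monochloride, ClI
Why: Electrophilic aromatic iodination (SEAr) at C5, which is para to the chelated 2-OH, ortho to the 4-OH and less hindered than C3 between the two hydroxyls; one equivalent of ICl limits di-iodination.

**Step 8**
Reactants: 12 (2S,4S)-2-(7-methoxy-2,2-dimethyl-2H-chromen-6-yl)-4-methylhex-5-yn-2-ol; 14 1-(2,4-dihydroxy-5-iodophenyl)ethan-1-one
Product: 16 1-[6-hydroxy-2-[(2S,4S)-4-hydroxy-4-(7-methoxy-2,2-dimethyl-2H-chromen-6-yl)pentan-2-yl]-1-benzofuran-5-yl]ethan-1-one (CNP0233723.1), via o-alkynylphenol 15 (not isolated)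
Conditions: PdCl2(PPh3)2 (5 mol%), CuI (10 mol%), Et3N, DMF, 70 °C, Ar
Reagents that add atoms: none
Why: Sonogashira coupling to o-alkynylphenol 15 followed in the same pot by Cu/Pd- and base-assisted 5-endo-dig hydroalkoxylation by the 4-OH (Castro–Stephens-type benzofuran annulation) while the chelated 2-OH stays free; the basic medium spares the acid-labile tertiary benzylic alcohol and neither stereocentre is touched.

**Compound list**
1 | precocene I (7-methoxy-2,2-dimethyl-2H-chromene) | COc1ccc2c(c1)OC(C)(C)C=C2 | starting material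
2 | aryl iminium chloride, N-[(7-methoxy-2,2-dimethyl-2H-chromen-6-yl)methylidene]-N-methylmethanaminium chloride (not isolated) | COc1cc2c(cc1C=[N+](C)C)C=CC(C)(C)O2.[Cl-] | intermediate
3 | 7-methoxy-2,2-dimethyl-2H-chromene-6-carbaldehyde | COc1cc2c(cc1C=O)C=CC(C)(C)O2 | intermediate
4 | bromomagnesium alkoxide of 5 (racemic, not isolated) | COc1cc2c(cc1C(C)O[Mg]Br)C=CC(C)(C)O2 | intermediate
5 | rac-1-(7-methoxy-2,2-dimethyl-2H-chromen-6-yl)ethan-1-ol | COc1cc2c(cc1C(C)O)C=CC(C)(C)O2 | intermediate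
6 | encecalin, 1-(7-methoxy-2,2-dimethyl-2H-chromen-6-yl)ethan-1-one | COc1cc2c(cc1C(C)=O)C=CC(C)(C)O2 | intermediate
7 | allylboronic acid pinacol ester (2-allyl-4,4,5,5-tetramethyl-1,3,2-dioxaborolane) | C=CCB1OC(C)(C)C(C)(C)O1 | starting material
8 | O-B(pin) borate of 9, (S)-2-{[2-(7-methoxy-2,2-dimethyl-2H-chromen-6-yl)pent-4-en-2-yl]oxy}-4,4,5,5-tetramethyl-1,3,2-dioxaborolane (not isolated) | COc1cc2c(cc1[C@@](C)(OB3OC(C)(C)C(C)(C)O3)CC=C)C=CC(C)(C)O2 | intermediate
9 | (S)-2-(7-methoxy-2,2-dimethyl-2H-chromen-6-yl)pent-4-en-2-ol | COc1cc2c(cc1[C@@](C)(O)CC=C)C=CC(C)(C)O2 | intermediate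
10 | (triisopropylsilyl)acetylene | C#C[Si](C(C)C)(C(C)C)C(C)C | starting material
11 | (2S,4S)-2-(7-methoxy-2,2-dimethyl-2H-chromen-6-yl)-4-methyl-6-(triisopropylsilyl)hex-5-yn-2-ol | COc1cc2c(cc1[C@@](C)(O)C[C@H](C)C#C[Si](C(C)C)(C(C)C)C(C)C)C=CC(C)(C)O2 | intermediate
12 | (2S,4S)-2-(7-methoxy-2,2-dimethyl-2H-chromen-6-yl)-4-methylhex-5-yn-2-ol | COc1cc2c(cc1[C@@](C)(O)C[C@H](C)C#C)C=CC(C)(C)O2 | intermediate
13 | 2',4'-dihydroxyacetophenone, 1-(2,4-dihydroxyphenyl)ethan-1-one | CC(=O)c1ccc(O)cc1O | starting material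
14 | 1-(2,4-dihydroxy-5-iodophenyl)ethan-1-one | CC(=O)c1cc(I)c(O)cc1O | intermediate
15 | o-alkynylphenol, 1-{2,4-dihydroxy-5-[(3S,5S)-5-hydroxy-5-(7-methoxy-2,2-dimethyl-2H-chromen-6-yl)-3-methylhex-1-yn-1-yl]phenyl}ethan-1-one (not isolated) | COc1cc2c(cc1[C@@](C)(O)C[C@H](C)C#Cc1cc(C(C)=O)c(O)cc1O)C=CC(C)(C)O2 | intermediate
16 | 1-[6-hydroxy-2-[(2S,4S)-4-hydroxy-4-(7-methoxy-2,2-dimethyl-2H-chromen-6-yl)pentan-2-yl]-1-benzofuran-5-yl]ethan-1-one (CNP0233723.1) | COc1cc2c(cc1[C@@](C)(O)C[C@H](C)c1cc3cc(C(C)=O)c(O)cc3o1)C=CC(C)(C)O2 | target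

**Step count**
Total steps: 8. Longest linear sequence: 7 (steps 1–6 and 8); step 7 is a one-step side branch.

**Three steps most likely to fail**

Step 5 (the new step). Risks are weak direction by a neutral tertiary OH, the linear (six-membered chelate) regioisomer, alkene isomerisation and a mismatched diastereomer ratio. The fallback uses known chemistry only, sets out from ketone 6 and comes back at 11. It takes the methine centre from the chiral pool and sets the carbinol by the known Cu(I)/Josiphos-catalysed asymmetric 1,2-addition of β-branched Grignard reagents to aryl methyl ketones. Commercial methyl (S)-3-hydroxy-2-methylpropanoate is silylated (TBSCl, imidazole) to methyl (S)-3-((tert-butyldimethylsilyl)oxy)-2-methylpropanoate F1. DIBAL-H at −78 °C gives (S)-3-((tert-butyldimethylsilyl)oxy)-2-methylpropanal F2. Ohira–Bestmann homologation (K2CO3, MeOH) gives (R)-tert-butyldimethyl((2-methylbut-3-yn-1-yl)oxy)silane F3. C-silylation (n-BuLi, then TIPSCl) gives (R)-tert-butyldimethyl((2-methyl-4-(triisopropylsilyl)but-3-yn-1-yl)oxy)silane F4. Acidic methanolysis (CSA, MeOH) gives (R)-2-methyl-4-(triisopropylsilyl)but-3-yn-1-ol F5, and an Appel reaction (CBr4, PPh3) gives (R)-(4-bromo-3-methylbut-1-yn-1-yl)triisopropylsilane F6. Magnesium converts F6 into (R)-(2-methyl-4-(triisopropylsilyl)but-3-yn-1-yl)magnesium bromide F7. This adds to 6 under CuBr·SMe2/Josiphos catalysis (t-BuOMe, −78 °C, ligand enantiomer for Si-face attack) to give the bromomagnesium alkoxide of 11 F8, and NH4Cl work-up gives 11, from which steps 6 and 8 follow as written.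

Step 4. The ortho-methoxy, electron-rich ketone may react slowly or with eroded er in the catalytic allylboration. The fallback sets out from 6 and comes back at 9, and replaces catalyst-controlled addition by a stereospecific lithiation–borylation. CBS reduction ((S)-Me-CBS, BH3·SMe2) gives (R)-1-(7-methoxy-2,2-dimethyl-2H-chromen-6-yl)ethan-1-ol F9. Carbamoylation (iPr2NCOCl, Et3N) gives (R)-1-(7-methoxy-2,2-dimethyl-2H-chromen-6-yl)ethyl diisopropylcarbamate F10. s-BuLi (Et2O, −78 °C) gives the configurationally stable (R)-α-lithio carbamate F11, which is borylated with 7 with retention to the lithium allyl boronate complex F12. 1,2-Migration of the allyl group with inversion (MgBr2/MeOH, warming) gives the tertiary boronic ester (R)-2-[2-(7-methoxy-2,2-dimethyl-2H-chromen-6-yl)pent-4-en-2-yl]-4,4,5,5-tetramethyl-1,3,2-dioxaborolane F13. NaOH/H2O2 oxidation with retention gives 9.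

Step 8. The one-pot coupling/annulation on the unprotected, chelated iodophenol may stall at 15, give Glaser dimer of 12, or be poisoned by the free phenols. The fallback sets out from 14 (with 12), comes back at 15 and then 16, and separates C–C coupling from ring closure with masked phenols. 14 is acetylated (Ac2O, pyridine, DMAP) to 4-acetyl-6-iodo-1,3-phenylene diacetate F14. Sonogashira coupling with 12 at rt (Pd(PPh3)4, CuI, Et3N, THF) gives the isolable 4-acetyl-6-[(3S,5S)-5-hydroxy-5-(7-methoxy-2,2-dimethyl-2H-chromen-6-yl)-3-methylhex-1-yn-1-yl]-1,3-phenylene diacetate F15. K2CO3/MeOH removes both acetates to give 15, which is closed in a separate base-mediated 5-endo-dig cyclisation (Cs2CO3, DMF, 60 °C) to 16.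

**Further compounds**
F1 | step 5 | methyl (S)-3-((tert-butyldimethylsilyl)oxy)-2-methylpropanoate | CC(C)(C)[Si](C)(C)OC[C@H](C)C(=O)OC
F2 | step 5 | (S)-3-((tert-butyldimethylsilyl)oxy)-2-methylpropanal | CC(C)(C)[Si](C)(C)OC[C@H](C)C=O
F3 | step 5 | (R)-tert-butyldimethyl((2-methylbut-3-yn-1-yl)oxy)silane | CC(C)(C)[Si](C)(C)OC[C@H](C)C#C
F4 | step 5 | (R)-tert-butyldimethyl((2-methyl-4-(triisopropylsilyl)but-3-yn-1-yl)oxy)silane | CC(C)(C)[Si](C)(C)OC[C@H](C)C#C[Si](C(C)C)(C(C)C)C(C)C
F5 | step 5 | (R)-2-methyl-4-(triisopropylsilyl)but-3-yn-1-ol | OC[C@H](C)C#C[Si](C(C)C)(C(C)C)C(C)C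
F6 | step 5 | (R)-(4-bromo-3-methylbut-1-yn-1-yl)triisopropylsilane | BrC[C@H](C)C#C[Si](C(C)C)(C(C)C)C(C)C
F7 | step 5 | (R)-(2-methyl-4-(triisopropylsilyl)but-3-yn-1-yl)magnesium bromide | Br[Mg]C[C@H](C)C#C[Si](C(C)C)(C(C)C)C(C)C
F8 | step 5 | bromomagnesium alkoxide of 11 | COc1cc2c(cc1[C@@](C)(O[Mg]Br)C[C@H](C)C#C[Si](C(C)C)(C(C)C)C(C)C)C=CC(C)(C)O2
F9 | step 4 | (R)-1-(7-methoxy-2,2-dimethyl-2H-chromen-6-yl)ethan-1-ol | COc1cc2c(cc1[C@@H](C)O)C=CC(C)(C)O2
F10 | step 4 | (R)-1-(7-methoxy-2,2-dimethyl-2H-chromen-6-yl)ethyl diisopropylcarbamate | COc1cc2c(cc1[C@@H](C)OC(=O)N(C(C)C)C(C)C)C=CC(C)(C)O2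
F11 | step 4 | (R)-α-lithio carbamate, (R)-1-lithio-1-(7-methoxy-2,2-dimethyl-2H-chromen-6-yl)ethyl diisopropylcarbamate | COc1cc2c(cc1[C@@]([Li])(C)OC(=O)N(C(C)C)C(C)C)C=CC(C)(C)O2
F12 | step 4 | lithium allyl boronate complex of F11 with 7 | COc1cc2c(cc1[C@@]([B-]3(CC=C)OC(C)(C)C(C)(C)O3)(C)OC(=O)N(C(C)C)C(C)C)C=CC(C)(C)O2.[Li+]
F13 | step 4 | (R)-2-[2-(7-methoxy-2,2-dimethyl-2H-chromen-6-yl)pent-4-en-2-yl]-4,4,5,5-tetramethyl-1,3,2-dioxaborolane | COc1cc2c(cc1[C@@](C)(B3OC(C)(C)C(C)(C)O3)CC=C)C=CC(C)(C)O2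
F14 | step 8 | 4-acetyl-6-iodo-1,3-phenylene diacetate | CC(=O)Oc1cc(OC(C)=O)c(C(C)=O)cc1I
F15 | step 8 | 4-acetyl-6-[(3S,5S)-5-hydroxy-5-(7-methoxy-2,2-dimethyl-2H-chromen-6-yl)-3-methylhex-1-yn-1-yl]-1,3-phenylene diacetate | COc1cc2c(cc1[C@@](C)(O)C[C@H](C)C#Cc1cc(C(C)=O)c(OC(C)=O)cc1OC(C)=O)C=CC(C)(C)O2
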